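## Structural features

The target is a biflavanoid. An upper 5,7,3',4'-tetrahydroxyflavan (rings A, C and B, no oxygen on C3) is joined through its C4 to C8 of a lower (+)-catechin unit. The upper ring C holds two stereocentres, C2 (S) and C4 (S), which stand 1,3 to each other across the C3 methylene and are cis. The lower ring C holds the adjacent, trans pair C2 (R) and C3 (S) of catechin. Upper C4 is a doubly benzylic methine between two phloroglucinol-type rings, each with two ortho oxygens. The C4–C8 bond is therefore very crowded and, like the interflavan bond of proanthocyanidins, can break heterolytically under acid. The free compound, with eight phenols and one secondary alcohol, is sensitive to air and base, so the hydroxyls should stay masked until the last flask. The real difficulty is to form the congested C4–C8 bond with absolute control at C4, and then to set C2 relative to C4 without exposing C4 to acid or strong base. The key step exploits the fact that upper C3 is a bare CH2 between C2 and C4: C2=C3 can be closed by metathesis between an aryl 1-arylvinyl ether on O1 of ring A and a vinyl group on C4, and the C4 aryl group can then steer hydrogenation of that double bond in ring C.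

## Logic of the disconnections

**21 to 20.** The two hydrogens on C2 and C3 of the upper ring C are removed and nine O–benzyl bonds are restored. C2 is the one stereocentre that can be derived from its neighbour, so it is stored as an sp2 carbon. The polyphenol then appears only at the end and one stereocentre leaves the problem. The forward step must add hydrogen to C2=C3 on the face away from the C4 substituent, cleave nine benzyl ethers, and spare the benzylic C2–O1 and C4–C8 bonds.

**20 to 19.** The C2=C3 bond is cut. C2 becomes the α-carbon of an enol ether on O1, and C3 the inner carbon of a vinyl group on C4. Ring C is opened and no stereocentre is involved. The forward step needs a catalyst that starts at the vinyl group, accepts an electron-rich 1,1-disubstituted enol ether, and is neither acidic nor a hydride source, because C4 in 19 is doubly benzylic and allylic.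

**19 to 18.** The terminal =CH2 is cut from C2, leaving the carbonyl group of 18. An aryl ester is easier to make and store than an enol ether, and methylenation adds exactly the carbon that metathesis later expels. The forward step must be non-acidic, non-basic, and must ignore the vinyl group.

**18 to 15 and 16.** The O1–acyl bond is cut; 16 is used as 17. Ring B with its two oxygens is then a purchased benzoic acid. The forward step must acylate a phenol with a large ortho substituent under conditions too mild to move the C4 vinyl double bond.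

**15 to 14.** The O1–H of 15 is masked as the allyl ether of 14. Ring A has three oxygens and only O1 may be free at the acylation. The allyl group is small, inert to hydride, base and organocopper species, and leaves under neutral conditions, which C4 requires. The forward step must remove it with zerovalent palladium without touching the C4 vinyl group.

**14 to 6 and 13.** The C4–C8 bond is cut with allylic transposition. C4 becomes the γ-carbon of 6, and C8 of the lower unit the aryl nucleophile 13. This is the most simplifying cut: two fragments of similar size, the vinyl group arises from the transposition, and C4 is created under catalyst control. Ring A is the electrophile because its C4 carbon can then come from a formyl group placed ortho to the future O1. The lower unit is the nucleophile because its C8 halide is directly accessible. The forward step needs γ-selective, face-selective transfer of a di-ortho-substituted aryl group to a carbon that itself carries a di-ortho-substituted ring, before the electron-rich phosphate ionises.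

**13 back to 7.** The C8–B bond leads to 10, the C8–Br bond to 9, and the O–benzyl bonds, in two stages, to 8 and 7. Compound 7 supplies the whole lower skeleton and both lower stereocentres. The forward steps need substitution at C8 and not C6, and halogen–lithium exchange faster than attack on benzyl ethers.

**6 back to 3.** The P–O bond leads to 5, a change of oxidation level to 4, and the Cα=Cβ bond of 4 to 3. This is a standard two-carbon homologation; the E geometry must be secured.

**3 back to 1.** The O–allyl bond leads to 2 and the aryl–CHO bond to 1. The two ortho positions of 1 are equivalent, so ortho-formylation can give only one product. It fixes in one step which carbon becomes C4 and which oxygen becomes O1. The forward step must formylate ortho, not para, to the hydroxyl.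

## Other disconnections considered

**Alternative 1:** The cut takes lower ring A apart at C8–C8a and C6–C7, so that this ring is assembled late from an alkyne and a four-carbon ketene precursor.
- **Forward step.** Siloxyalkyne A1, carried on C4 of a finished 2,4-cis upper flavan, would be heated with 3-(benzyloxy)cyclobut-2-en-1-one A2. Ring opening of A2 to a vinylketene, [2+2] cycloaddition with the electron-rich alkyne, opening of the new cyclobutenone and six-electron electrocyclisation with tautomerisation should give phenol A3. Its new ring carries a free hydroxyl, a benzyloxy and a triisopropylsiloxy group.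
- **In favour.** The polarity of ketene and ynol ether fixes the regiochemistry. The crowded C4–aryl bond is not made by aryl transfer to a hindered carbon; the ring grows from a slim alkyne. The three oxygens emerge differentiated. On these two points the alternative is better than the chosen plan. Its neutral thermal conditions are the equal of the metathesis as regards the acid-labile C4.
- **Against.** A3 is not yet a flavan-3-ol. Lower ring C with C2 and C3 must still be built on the new ring, which replaces by synthesis what 7 supplies for nothing. The upper ring C with both stereocentres must exist before the key step, so the question answered by the metathesis is passed to another method. The C4–H of A1 is propargylic as well as doubly benzylic and may epimerise on heating. A1 and A2 each need several steps.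
- **Comparison.** On structure, the key step is spent on an aromatic ring that can be bought. On mechanism, it is a clean pericyclic cascade. On step economy, it is clearly longer.

**Alternative 2:** The cut is lower C4–C4a, so that lower ring C is closed last by an arene attacking an epoxide.
- **Forward step.** AuCl3 with AgOTf (a cationic trivalent gold Lewis acid) would activate the oxirane of aryl ether A4. The single unsubstituted carbon ortho to the ether oxygen would open it at the CH2 end (endo mode, six-membered ring) to give A5, the octabenzyl ether of 21 with the lower 3-hydroxyl free.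
- **In favour.** The position of attack on the ring is unambiguous, whereas the chosen plan relies on the inherent C8 preference of a bromination; on this point the alternative is better. Lower C3 is carried unchanged from the epoxide. The free 3-hydroxyl is differentiated, which the chosen plan does not offer. Both plans end with the same global hydrogenolysis and are equal there.
- **Against.** A Lewis acid meets a substrate with the acid-labile upper C4–aryl bond and a benzylic ether carbon bearing an electron-rich aryl ring. Ionisation there would scramble lower C2, and exo-mode opening would give a dihydrobenzofuran. The ether bond of A4 has to be made at an electron-rich benzylic carbon with full stereochemical fidelity. A4 already contains the complete upper unit, so the hard part (C4 and upper C2) is left unsolved.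
- **Comparison.** On structure, the lower unit is built instead of bought. On mechanism, it is a cationic cyclisation, against a neutral metathesis. On step economy, it is longer.

**Alternative 3:** The cut is upper O1–C2, in a precursor whose C4 bears two identical phloroglucinol rings.
- **Forward step.** PPh3 and diisopropyl azodicarboxylate would activate the benzylic carbinol of A6. One of the two diastereotopic ortho phenols would displace it with inversion, closing upper ring C, setting C2, and making C4 stereogenic by group selection, to give A7.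
- **In favour.** C4 is not stereogenic in A6, and its two aryl bonds can be made by ordinary cationic arylation without hindered organometallic coupling. Only the carbinol must be set by a reagent, and a chair-like closure with both aryl groups equatorial should favour 2,4-cis. If that selection is high, the alternative is the equal of, or better than, the chosen plan in stereocontrol: one reagent-controlled centre yields both C2 and C4, where the chosen plan needs a catalyst for C4 and facial control for C2. It also avoids any acid-sensitive enol ether.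
- **Against.** The size of the group selection is hard to predict. Activation of an electron-rich benzylic carbinol can leak into ionisation, with loss of inversion or elimination. A7 carries only a phenol ring where 21 has a whole catechin, so lower ring C with two stereocentres must still be built.
- **Comparison.** On structure, it solves the upper unit neatly but not the lower one. On mechanism, it is substitution with inversion, against metathesis plus hydrogenation. On step economy, it is shorter to the upper unit and longer to 21.

Key step: step 14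

Remark 1: 3,5-bis(benzyloxy)phenol and 3,4-bis(benzyloxy)benzoic acid are taken as purchased; each is a routine benzylation product of phloroglucinol or 3,4-dihydroxybenzoic acid.
Remark 2: the sense of induction of the chiral NHC–copper catalyst on this substrate class is assumed to be assignable on a model allylic phosphate; the ligand enantiomer leading to (1S)-14 is meant throughout.

Step 1
Reactants: 1 3,5-bis(benzyloxy)phenol
Product: 2 2,4-bis(benzyloxy)-6-hydroxybenzaldehyde
Conditions: MgCl2, Et3N, (CH2O)n, MeCN, reflux; 1 M HCl work-up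
Reagents that add atoms: paraformaldehyde (as formaldehyde), C=O
Why: Casnati–Skattebøl ortho-formylation: the magnesium phenoxide delivers formaldehyde to the carbon ortho to oxygen and a second formaldehyde oxidises the benzylic alkoxide. The two ortho carbons of 1 are equivalent, so one regioisomer is expected, with the future C4 carbon and the future O1 hydroxyl fixed.

Step 2
Reactants: 2 2,4-bis(benzyloxy)-6-hydroxybenzaldehyde
Product: 3 2-(allyloxy)-4,6-bis(benzyloxy)benzaldehyde
Conditions: allyl bromide, K2CO3, DMF, 50 °C
Reagents that add atoms: allyl bromide, C=CCBr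
Why: Williamson etherification of the chelated phenol. The allyl ether is stable to hydride, base and organocopper species and is later removed under neutral conditions, which the acid-labile C4 demands.

Step 3
Reactants: 3 2-(allyloxy)-4,6-bis(benzyloxy)benzaldehyde
Product: 4 ethyl (2E)-3-[2-(allyloxy)-4,6-bis(benzyloxy)phenyl]prop-2-enoate
Conditions: (EtO)2P(O)CH2CO2Et, NaH, THF, 0 °C → rt
Reagents that add atoms: triethyl phosphonoacetate, CCOC(=O)CP(=O)(OCC)OCC
Why: Horner–Wadsworth–Emmons olefination; the stabilised phosphonate anion should give the E enoate and tolerates the two ortho substituents.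

Step 4
Reactants: 4 ethyl (2E)-3-[2-(allyloxy)-4,6-bis(benzyloxy)phenyl]prop-2-enoate
Product: 5 (2E)-3-[2-(allyloxy)-4,6-bis(benzyloxy)phenyl]prop-2-en-1-ol
Conditions: i-Bu2AlH, CH2Cl2, −78 °C; aqueous potassium sodium tartrate
Reagents that add atoms: none
Why: 1,2-reduction of the enoate by the aluminium hydride at low temperature gives the allylic alcohol and leaves the ethers and the alkene geometry untouched.

Step 5
Reactants: 5 (2E)-3-[2-(allyloxy)-4,6-bis(benzyloxy)phenyl]prop-2-en-1-ol
Product: 6 (2E)-3-[2-(allyloxy)-4,6-bis(benzyloxy)phenyl]prop-2-en-1-yl diethyl phosphate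
Conditions: ClP(O)(OEt)2, pyridine, DMAP (cat.), CH2Cl2, 0 °C
Reagents that add atoms: diethyl chlorophosphate, CCOP(=O)(Cl)OCC
Why: O-phosphorylation gives the leaving group that copper chemistry needs for γ-selectivity. The two ortho substituents twist the ring out of conjugation with the alkene, which should temper ionisation; 6 is nevertheless kept cold and used promptly.

Step 6
Reactants: 7 (+)-catechin, (2R,3S)
Product: 8 5,7,3',4'-tetra-O-benzyl-(+)-catechin
Conditions: BnBr, K2CO3, DMF, 0 °C → rt
Reagents that add atoms: benzyl bromide, BrCc1ccccc1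
Why: Williamson benzylation; the carbonate deprotonates only the four phenols, so the secondary alcohol stays free and the stereocentres are not touched.

Step 7
Reactants: 8 5,7,3',4'-tetra-O-benzyl-(+)-catechin
Product: 9 3,5,7,3',4'-penta-O-benzyl-(+)-catechin
Conditions: NaH, BnBr, n-Bu4NI (cat.), THF/DMF, 0 °C → rt
Reagents that add atoms: benzyl bromide, BrCc1ccccc1
Why: Williamson etherification of the 3-alkoxide. With all phenols capped, the base-mediated opening of ring C that epimerises C2 is not available.

Step 8
Reactants: 9 3,5,7,3',4'-penta-O-benzyl-(+)-catechin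
Product: 10 8-bromo-3,5,7,3',4'-penta-O-benzyl-(+)-catechin
Conditions: NBS, CH2Cl2, −78 °C → rt
Reagents that add atoms: N-bromosuccinimide, O=C1CCC(=O)N1Br
Why: Electrophilic aromatic bromination; in 5,7-di-O-benzylated flavan-3-ols C8 is the established preferred site over C6, and one equivalent of reagent at low temperature should stop at the monobromide.

Step 9
Reactants: 10 8-bromo-3,5,7,3',4'-penta-O-benzyl-(+)-catechin
Product: 13 2-(3,5,7,3',4'-penta-O-benzylcatechin-8-yl)-5,5-dimethyl-1,3,2-dioxaborinane, via 8-lithio-penta-O-benzylcatechin 11 (not isolated), via lithium trimethoxy(penta-O-benzylcatechin-8-yl)borate 12 (not isolated)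
Conditions: n-BuLi, THF, −78 °C; B(OMe)3, −78 °C → rt; neopentyl glycol, AcOH, rt
Reagents that add atoms: trimethyl borate, COB(OC)OC; neopentyl glycol, OCC(C)(C)CO
Why: Bromine–lithium exchange at −78 °C is faster than attack on benzyl ethers. The aryllithium is trapped as the borate, and ligand exchange with the diol gives the neopentyl glycol ester that transfers aryl groups to copper.

Step 10
Reactants: 6 (2E)-3-[2-(allyloxy)-4,6-bis(benzyloxy)phenyl]prop-2-en-1-yl diethyl phosphate; 13 2-(3,5,7,3',4'-penta-O-benzylcatechin-8-yl)-5,5-dimethyl-1,3,2-dioxaborinane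
Product: 14 8-{(1S)-1-[2-(allyloxy)-4,6-bis(benzyloxy)phenyl]prop-2-en-1-yl}-3,5,7,3',4'-penta-O-benzyl-(+)-catechin
Conditions: CuCl (10 mol%), chiral hydroxyl-bearing imidazolinium chloride (NHC precursor, 11 mol%), NaOMe, THF, 30 °C
Reagents that add atoms: none
Why: Copper-catalysed enantioselective SN2' allylic arylation: methoxide activates the boronate, the aryl group passes to the NHC-bound monovalent copper, which attacks the alkene anti to the phosphate, and reductive elimination at the γ-carbon gives the branched 1,1-diarylpropene. C4 is set as (S) by the chiral ligand (catalyst control). Because 13 is a single enantiomer, any minor C4 epimer is a diastereomer and can be removed.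

Step 11
Reactants: 14 8-{(1S)-1-[2-(allyloxy)-4,6-bis(benzyloxy)phenyl]prop-2-en-1-yl}-3,5,7,3',4'-penta-O-benzyl-(+)-catechin
Product: 15 8-{(1S)-1-[2,4-bis(benzyloxy)-6-hydroxyphenyl]prop-2-en-1-yl}-3,5,7,3',4'-penta-O-benzyl-(+)-catechin
Conditions: Pd(PPh3)4 (5 mol%), morpholine, THF, rt
Reagents that add atoms: none
Why: Tsuji–Trost deallylation: zerovalent palladium ionises only the allyl aryl ether and morpholine traps the allyl fragment. The C4 vinyl group has no leaving group and the neutral medium cannot ionise or deprotonate C4.

Step 12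
Reactants: 15 8-{(1S)-1-[2,4-bis(benzyloxy)-6-hydroxyphenyl]prop-2-en-1-yl}-3,5,7,3',4'-penta-O-benzyl-(+)-catechin; 16 3,4-bis(benzyloxy)benzoic acid
Product: 18 3,5-bis(benzyloxy)-2-[(1S)-1-(3,5,7,3',4'-penta-O-benzylcatechin-8-yl)prop-2-en-1-yl]phenyl 3,4-bis(benzyloxy)benzoate, via 3,4-bis(benzyloxy)benzoyl chloride 17 (not isolated)
Conditions: (COCl)2, DMF (cat.), CH2Cl2, rt; then Et3N, DMAP, CH2Cl2, 0 °C → rt
Reagents that add atoms: none
Why: Acylation of the phenol by the acid chloride with nucleophilic catalysis by DMAP, which should overcome the large ortho substituent. The amine base is too weak to move the C4 double bond into conjugation.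

Step 13
Reactants: 18 3,5-bis(benzyloxy)-2-[(1S)-1-(3,5,7,3',4'-penta-O-benzylcatechin-8-yl)prop-2-en-1-yl]phenyl 3,4-bis(benzyloxy)benzoate
Product: 19 8-{(1S)-1-[2,4-bis(benzyloxy)-6-({1-[3,4-bis(benzyloxy)phenyl]ethenyl}oxy)phenyl]prop-2-en-1-yl}-3,5,7,3',4'-penta-O-benzyl-(+)-catechin
Conditions: Cp2TiMe2, toluene/THF, 65 °C, dark; filtration through basic Al2O3
Reagents that add atoms: dimethyltitanocene, [CH3-].[CH3-].[Ti+4].[cH-]1cccc1.[cH-]1cccc1
Why: Petasis methylenation: on heating the reagent loses methane to give Cp2Ti=CH2, which adds [2+2] to the ester carbonyl and cycloreverts to the enol ether. The reagent is neither acidic nor basic, so C4 and the vinyl group should survive, and aryl esters are good substrates.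

Step 14
Reactants: 19 8-{(1S)-1-[2,4-bis(benzyloxy)-6-({1-[3,4-bis(benzyloxy)phenyl]ethenyl}oxy)phenyl]prop-2-en-1-yl}-3,5,7,3',4'-penta-O-benzyl-(+)-catechin
Product: 20 (4S)-5,7-bis(benzyloxy)-2-[3,4-bis(benzyloxy)phenyl]-4-(3,5,7,3',4'-penta-O-benzylcatechin-8-yl)-4H-chromene (nona-O-benzyl 4-(catechin-8-yl)flav-2-ene)
Conditions: Mo(=CHCMe2Ph)(=N-2,6-i-Pr2C6H3)[OCMe(CF3)2]2 (15 mol%), C6H6, 25 → 50 °C, argon, open to a bubbler
Reagents that add atoms: none
Why: The hexavalent molybdenum alkylidene exchanges first with the monosubstituted C4 vinyl group, the most accessible alkene, which places the metal on C3. Intramolecular [2+2] cycloaddition of this alkylidene with the 1,1-disubstituted enol ether C=CH2 on O1, followed by cycloreversion, forms C2=C3, and the methylidene left on the metal releases ethylene when it takes up the next vinyl group. The closest known reaction type is ring-closing metathesis of olefinic enol ethers obtained by ester methylenation, which gives five- to seven-membered cyclic enol ethers, benzo-fused ones included. Ring C closes as a six-membered ring in which O1, C8a, C4a and C4 tether the two alkene carbons, so the new trisubstituted double bond is endocyclic and necessarily cis. No stereocentre is created, and C4 is kept because the catalyst is neither acidic enough to ionise the doubly benzylic C4–C8 bond nor a source of metal hydride that could move the vinyl double bond into conjugation. The step needs chemoselectivity for one alkene pair, and the design secures it: the allyl ether was removed in step 11 and 19 holds no other alkene, free hydroxyl or carbonyl group. It also needs ring closure to outrun intermolecular metathesis, which the hindered vinyl group, the unreactive α-aryl enol ether and dilution should ensure. Loss of ethylene makes the closure irreversible in an open system.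

Step 15
Reactants: 20 (4S)-5,7-bis(benzyloxy)-2-[3,4-bis(benzyloxy)phenyl]-4-(3,5,7,3',4'-penta-O-benzylcatechin-8-yl)-4H-chromene
Product: 21 (2S,4S)-2-(3,4-dihydroxyphenyl)-4-[(2R,3S)-2-(3,4-dihydroxyphenyl)-3,5,7-trihydroxychroman-8-yl]chroman-5,7-diol (CNP0180676.1)
Conditions: H2 (1 atm), Pd(OH)2/C, THF/EtOAc, rt; then MeOH added, rt
Reagents that add atoms: none
Why: Heterogeneous hydrogenation adds both hydrogens to C2=C3 from the face opposite the pseudo-axial C4 aryl group, so the C2 aryl ends cis to the C4 aryl and C2 becomes (S) by substrate control. Hydrogenolysis then removes the nine benzyl ethers. The aprotic first stage keeps the enol ether from solvolysis before it is reduced.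

## Compound list

1 | 3,5-bis(benzyloxy)phenol | Oc1cc(OCc2ccccc2)cc(OCc2ccccc2)c1 | starting material
2 | 2,4-bis(benzyloxy)-6-hydroxybenzaldehyde | O=Cc1c(O)cc(OCc2ccccc2)cc1OCc1ccccc1 | intermediate
3 | 2-(allyloxy)-4,6-bis(benzyloxy)benzaldehyde | O=Cc1c(OCC=C)cc(OCc2ccccc2)cc1OCc1ccccc1 | intermediate
4 | ethyl (2E)-3-[2-(allyloxy)-4,6-bis(benzyloxy)phenyl]prop-2-enoate | CCOC(=O)/C=C/c1c(OCC=C)cc(OCc2ccccc2)cc1OCc1ccccc1 | intermediate
5 | (2E)-3-[2-(allyloxy)-4,6-bis(benzyloxy)phenyl]prop-2-en-1-ol | OC/C=C/c1c(OCC=C)cc(OCc2ccccc2)cc1OCc1ccccc1 | intermediate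
6 | (2E)-3-[2-(allyloxy)-4,6-bis(benzyloxy)phenyl]prop-2-en-1-yl diethyl phosphate | CCOP(=O)(OCC)OC/C=C/c1c(OCC=C)cc(OCc2ccccc2)cc1OCc1ccccc1 | intermediate
7 | (+)-catechin, (2R,3S) | Oc1cc(O)c2c(c1)O[C@H](c1ccc(O)c(O)c1)[C@@H](O)C2 | starting material
8 | 5,7,3',4'-tetra-O-benzyl-(+)-catechin, (2R,3S) | c1(OCc9ccccc9)cc(OCc9ccccc9)c2c(c1)O[C@H](c8ccc(OCc9ccccc9)c(OCc9ccccc9)c8)[C@@H](O)C2 | intermediate
9 | 3,5,7,3',4'-penta-O-benzyl-(+)-catechin, (2R,3S) | c1(OCc9ccccc9)cc(OCc9ccccc9)c2c(c1)O[C@H](c8ccc(OCc9ccccc9)c(OCc9ccccc9)c8)[C@@H](OCc9ccccc9)C2 | intermediate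
10 | 8-bromo-3,5,7,3',4'-penta-O-benzyl-(+)-catechin, (2R,3S) | Brc5c(OCc9ccccc9)cc(OCc9ccccc9)c6c5O[C@H](c8ccc(OCc9ccccc9)c(OCc9ccccc9)c8)[C@@H](OCc9ccccc9)C6 | intermediate
11 | 8-lithio-3,5,7,3',4'-penta-O-benzylcatechin, (2R,3S) | [Li]c5c(OCc9ccccc9)cc(OCc9ccccc9)c6c5O[C@H](c8ccc(OCc9ccccc9)c(OCc9ccccc9)c8)[C@@H](OCc9ccccc9)C6 | intermediate
12 | lithium trimethoxy(3,5,7,3',4'-penta-O-benzylcatechin-8-yl)borate, (2R,3S) | [Li+].CO[B-](OC)(OC)c5c(OCc9ccccc9)cc(OCc9ccccc9)c6c5O[C@H](c8ccc(OCc9ccccc9)c(OCc9ccccc9)c8)[C@@H](OCc9ccccc9)C6 | intermediate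
13 | 2-(3,5,7,3',4'-penta-O-benzylcatechin-8-yl)-5,5-dimethyl-1,3,2-dioxaborinane, (2R,3S) | CC7(C)COB(OC7)c5c(OCc9ccccc9)cc(OCc9ccccc9)c6c5O[C@H](c8ccc(OCc9ccccc9)c(OCc9ccccc9)c8)[C@@H](OCc9ccccc9)C6 | intermediate
14 | 8-{(1S)-1-[2-(allyloxy)-4,6-bis(benzyloxy)phenyl]prop-2-en-1-yl}-3,5,7,3',4'-penta-O-benzyl-(+)-catechin | c1(OCc9ccccc9)cc(OCc9ccccc9)cc(OCC=C)c1[C@H](C=C)c5c(OCc9ccccc9)cc(OCc9ccccc9)c6c5O[C@H](c8ccc(OCc9ccccc9)c(OCc9ccccc9)c8)[C@@H](OCc9ccccc9)C6 | intermediate
15 | 8-{(1S)-1-[2,4-bis(benzyloxy)-6-hydroxyphenyl]prop-2-en-1-yl}-3,5,7,3',4'-penta-O-benzyl-(+)-catechin | c1(OCc9ccccc9)cc(OCc9ccccc9)cc(O)c1[C@H](C=C)c5c(OCc9ccccc9)cc(OCc9ccccc9)c6c5O[C@H](c8ccc(OCc9ccccc9)c(OCc9ccccc9)c8)[C@@H](OCc9ccccc9)C6 | intermediate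
16 | 3,4-bis(benzyloxy)benzoic acid | OC(=O)c1ccc(OCc2ccccc2)c(OCc2ccccc2)c1 | starting material
17 | 3,4-bis(benzyloxy)benzoyl chloride | ClC(=O)c1ccc(OCc2ccccc2)c(OCc2ccccc2)c1 | intermediate
18 | 3,5-bis(benzyloxy)-2-[(1S)-1-(3,5,7,3',4'-penta-O-benzylcatechin-8-yl)prop-2-en-1-yl]phenyl 3,4-bis(benzyloxy)benzoate | c1(OCc9ccccc9)cc(OCc9ccccc9)cc(OC(=O)c8ccc(OCc9ccccc9)c(OCc9ccccc9)c8)c1[C@H](C=C)c5c(OCc9ccccc9)cc(OCc9ccccc9)c6c5O[C@H](c8ccc(OCc9ccccc9)c(OCc9ccccc9)c8)[C@@H](OCc9ccccc9)C6 | intermediate
19 | 8-{(1S)-1-[2,4-bis(benzyloxy)-6-({1-[3,4-bis(benzyloxy)phenyl]ethenyl}oxy)phenyl]prop-2-en-1-yl}-3,5,7,3',4'-penta-O-benzyl-(+)-catechin | c1(OCc9ccccc9)cc(OCc9ccccc9)cc(OC(=C)c8ccc(OCc9ccccc9)c(OCc9ccccc9)c8)c1[C@H](C=C)c5c(OCc9ccccc9)cc(OCc9ccccc9)c6c5O[C@H](c8ccc(OCc9ccccc9)c(OCc9ccccc9)c8)[C@@H](OCc9ccccc9)C6 | intermediate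
20 | (4S)-5,7-bis(benzyloxy)-2-[3,4-bis(benzyloxy)phenyl]-4-(3,5,7,3',4'-penta-O-benzylcatechin-8-yl)-4H-chromene | c1(OCc9ccccc9)cc(OCc9ccccc9)cc2OC(c8ccc(OCc9ccccc9)c(OCc9ccccc9)c8)=C[C@H](c5c(OCc9ccccc9)cc(OCc9ccccc9)c6c5O[C@H](c8ccc(OCc9ccccc9)c(OCc9ccccc9)c8)[C@@H](OCc9ccccc9)C6)c12 | intermediate
21 | (2S,4S)-2-(3,4-dihydroxyphenyl)-4-[(2R,3S)-2-(3,4-dihydroxyphenyl)-3,5,7-trihydroxychroman-8-yl]chroman-5,7-diol | Oc1cc(O)c2c(c1)O[C@H](c1ccc(O)c(O)c1)C[C@@H]2c1c(O)cc(O)c2c1O[C@H](c1ccc(O)c(O)c1)[C@@H](O)C2 | target

## Step count and least certain steps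

Total step count: 15. Longest linear sequence: 11 steps (steps 1 to 5, then 10 to 15, from 1); the branch from 7 runs over 10 steps.

**Step 10 (the least certain).**
- Risk: transfer of the di-ortho-substituted aryl group from boron to copper may be slow. Ionisation of the electron-rich phosphate and uncatalysed substitution could then take over, with loss of γ-selectivity and of control at C4, alongside protodeboronation.
- Fallback: it sets out from 10 (with 1 as partner) and returns at 15; it makes the C4–ring A bond inside one molecule by a pericyclic step.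
  - Stille coupling of 10 with (E)-3-(tributylstannyl)prop-2-en-1-ol [Pd2(dba)3, P(t-Bu)3, CsF, dioxane] would give (2E)-3-(3,5,7,3',4'-penta-O-benzylcatechin-8-yl)prop-2-en-1-ol F1.
  - Mitsunobu etherification of F1 with 1 (PPh3, diisopropyl azodicarboxylate, THF) would give 8-{(1E)-3-[3,5-bis(benzyloxy)phenoxy]prop-1-en-1-yl}-3,5,7,3',4'-penta-O-benzylcatechin F2.
  - Thermal aromatic Claisen rearrangement of F2 (PhNEt2, 180 °C) should move the allyl unit to one of the two equivalent ortho carbons and, after tautomerisation, give 15 with O1 already free.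
  - Cost: C4 is not controlled. The (1R)-epimer of 15, F3, is expected in a comparable amount and must be separated as a diastereomer and discarded. Steps 1 to 5, 9 and 11 would no longer be needed.

**Step 13.**
- Risk: incomplete methylenation of the ortho-substituted aryl ester at a temperature the substrate tolerates, and hydrolytic loss of the enol ether during isolation.
- Fallback: it sets out from 15 and returns at 19, bypassing 18. Palladium-catalysed C–O coupling of 15 with 1-[3,4-bis(benzyloxy)phenyl]ethenyl trifluoromethanesulfonate F4 would form the O1–C2 bond of the enol ether directly. F4 would be made from commercial 1-[3,4-bis(benzyloxy)phenyl]ethanone with KN(SiMe3)2 and PhNTf2. The coupling would use Pd2(dba)3, 2-(di-tert-butylphosphino)biphenyl and K3PO4 in toluene at 80 °C; the weak base is chosen to avoid moving the C4 double bond.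

**Step 14 (key step).**
- Risk: the alkylidene may fail to form at the crowded C4 vinyl group, or the catalyst may decompose before the hindered trisubstituted enol ether closes; decomposition products could then move the vinyl double bond into conjugation.
- Fallback: it sets out from 18 and returns at 20. A reduced titanium alkylidene, made from TiCl4, TMEDA, Zn, catalytic PbCl2 and CH3CHBr2 in THF/CH2Cl2, would exchange with the vinyl group and then olefinate the ester carbonyl within the same molecule. This stoichiometric carbonyl–olefin ring closure needs neither step 13 nor the molybdenum catalyst. No new compound is made (entry F0).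

**Step 15.**
- Risk: insufficient facial discrimination in the hydrogen addition, and hydrogenolytic opening of the benzylic C2–O1 bond during the long debenzylation.
- Fallback: it sets out from 20 and returns at 21, setting C2 by a reagent and not by the C4 substituent.
  - Mild hydrolysis of the enol ether (aqueous oxalic acid on SiO2, CH2Cl2, rt) would give (3S)-1-[3,4-bis(benzyloxy)phenyl]-3-[2,4-bis(benzyloxy)-6-hydroxyphenyl]-3-(3,5,7,3',4'-penta-O-benzylcatechin-8-yl)propan-1-one F5.
  - Corey–Bakshi–Shibata reduction [(S)-2-methyl-CBS-oxazaborolidine, BH3·SMe2, THF, −20 °C] should give the (1R,3S)-carbinol, (1R,3S)-1-[3,4-bis(benzyloxy)phenyl]-3-[2,4-bis(benzyloxy)-6-hydroxyphenyl]-3-(3,5,7,3',4'-penta-O-benzylcatechin-8-yl)propan-1-ol F6.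
  - Mitsunobu cyclisation (PPh3, diisopropyl azodicarboxylate, THF, 0 °C) would close O1–C2 with inversion to nona-O-benzyl 21, F7.
  - Hydrogenolysis (H2, Pd(OH)2/C) would then give 21.

## Further compounds

F1 | step 10 | (2E)-3-(3,5,7,3',4'-penta-O-benzylcatechin-8-yl)prop-2-en-1-ol | OC/C=C/c5c(OCc9ccccc9)cc(OCc9ccccc9)c6c5O[C@H](c8ccc(OCc9ccccc9)c(OCc9ccccc9)c8)[C@@H](OCc9ccccc9)C6
F2 | step 10 | 8-{(1E)-3-[3,5-bis(benzyloxy)phenoxy]prop-1-en-1-yl}-3,5,7,3',4'-penta-O-benzylcatechin | c1(OCc9ccccc9)cc(OCc9ccccc9)cc(OC/C=C/c5c(OCc9ccccc9)cc(OCc9ccccc9)c6c5O[C@H](c8ccc(OCc9ccccc9)c(OCc9ccccc9)c8)[C@@H](OCc9ccccc9)C6)c1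
F3 | step 10 | 8-{(1R)-1-[2,4-bis(benzyloxy)-6-hydroxyphenyl]prop-2-en-1-yl}-3,5,7,3',4'-penta-O-benzylcatechin (C4 epimer of 15) | c1(OCc9ccccc9)cc(OCc9ccccc9)cc(O)c1[C@@H](C=C)c5c(OCc9ccccc9)cc(OCc9ccccc9)c6c5O[C@H](c8ccc(OCc9ccccc9)c(OCc9ccccc9)c8)[C@@H](OCc9ccccc9)C6
F4 | step 13 | 1-[3,4-bis(benzyloxy)phenyl]ethenyl trifluoromethanesulfonate | C=C(OS(=O)(=O)C(F)(F)F)c1ccc(OCc2ccccc2)c(OCc2ccccc2)c1
F0 | step 14 | none | none
F5 | step 15 | (3S)-1-[3,4-bis(benzyloxy)phenyl]-3-[2,4-bis(benzyloxy)-6-hydroxyphenyl]-3-(3,5,7,3',4'-penta-O-benzylcatechin-8-yl)propan-1-one | c1(OCc9ccccc9)cc(OCc9ccccc9)cc(O)c1[C@H](CC(=O)c8ccc(OCc9ccccc9)c(OCc9ccccc9)c8)c5c(OCc9ccccc9)cc(OCc9ccccc9)c6c5O[C@H](c8ccc(OCc9ccccc9)c(OCc9ccccc9)c8)[C@@H](OCc9ccccc9)C6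
F6 | step 15 | (1R,3S)-1-[3,4-bis(benzyloxy)phenyl]-3-[2,4-bis(benzyloxy)-6-hydroxyphenyl]-3-(3,5,7,3',4'-penta-O-benzylcatechin-8-yl)propan-1-ol | c1(OCc9ccccc9)cc(OCc9ccccc9)cc(O)c1[C@H](C[C@@H](O)c8ccc(OCc9ccccc9)c(OCc9ccccc9)c8)c5c(OCc9ccccc9)cc(OCc9ccccc9)c6c5O[C@H](c8ccc(OCc9ccccc9)c(OCc9ccccc9)c8)[C@@H](OCc9ccccc9)C6
F7 | step 15 | nona-O-benzyl 21, (2S,4S) upper unit and (2R,3S) lower unit | c1(OCc9ccccc9)cc(OCc9ccccc9)c2c(c1)O[C@H](c8ccc(OCc9ccccc9)c(OCc9ccccc9)c8)C[C@@H]2c5c(OCc9ccccc9)cc(OCc9ccccc9)c6c5O[C@H](c8ccc(OCc9ccccc9)c(OCc9ccccc9)c8)[C@@H](OCc9ccccc9)C6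
A1 | alternative 1 | (2S)-2,4-cis-5,7,3',4'-tetra-O-benzyl-4-[(triisopropylsilyloxy)ethynyl]flavan | c1(OCc9ccccc9)cc(OCc9ccccc9)c2c(c1)O[C@H](c8ccc(OCc9ccccc9)c(OCc9ccccc9)c8)C[C@@H]2C#CO[Si](C(C)C)(C(C)C)C(C)C
A2 | alternative 1 | 3-(benzyloxy)cyclobut-2-en-1-one | O=C1CC(OCc2ccccc2)=C1
A3 | alternative 1 | (2S)-2,4-cis-5,7,3',4'-tetra-O-benzyl-4-[4-(benzyloxy)-2-hydroxy-6-(triisopropylsilyloxy)phenyl]flavan | c1(OCc9ccccc9)cc(OCc9ccccc9)c2c(c1)O[C@H](c8ccc(OCc9ccccc9)c(OCc9ccccc9)c8)C[C@@H]2c5c(O)cc(OCc9ccccc9)cc5O[Si](C(C)C)(C(C)C)C(C)C
A4 | alternative 2 | (2S)-2,4-cis-5,7,3',4'-tetra-O-benzyl-4-[2,4-bis(benzyloxy)-6-{(R)-[3,4-bis(benzyloxy)phenyl][(2S)-oxiran-2-yl]methoxy}phenyl]flavan | c1(OCc9ccccc9)cc(OCc9ccccc9)c2c(c1)O[C@H](c8ccc(OCc9ccccc9)c(OCc9ccccc9)c8)C[C@@H]2c5c(OCc9ccccc9)cc(OCc9ccccc9)cc5O[C@H](c8ccc(OCc9ccccc9)c(OCc9ccccc9)c8)[C@@H]6CO6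
A5 | alternative 2 | octa-O-benzyl 21 with the lower 3-hydroxyl free | c1(OCc9ccccc9)cc(OCc9ccccc9)c2c(c1)O[C@H](c8ccc(OCc9ccccc9)c(OCc9ccccc9)c8)C[C@@H]2c5c(OCc9ccccc9)cc(OCc9ccccc9)c6c5O[C@H](c8ccc(OCc9ccccc9)c(OCc9ccccc9)c8)[C@@H](O)C6
A6 | alternative 3 | (1R)-1-[3,4-bis(benzyloxy)phenyl]-3,3-bis[2,4-bis(benzyloxy)-6-hydroxyphenyl]propan-1-ol | O[C@@H](c8ccc(OCc9ccccc9)c(OCc9ccccc9)c8)CC(c1c(O)cc(OCc9ccccc9)cc1OCc9ccccc9)c1c(O)cc(OCc9ccccc9)cc1OCc9ccccc9
A7 | alternative 3 | (2S)-2,4-cis-5,7,3',4'-tetra-O-benzyl-4-[2,4-bis(benzyloxy)-6-hydroxyphenyl]flavan | c1(OCc9ccccc9)cc(OCc9ccccc9)c2c(c1)O[C@H](c8ccc(OCc9ccccc9)c(OCc9ccccc9)c8)C[C@@H]2c5c(OCc9ccccc9)cc(OCc9ccccc9)cc5O
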